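**Plan**
1. Lettering: the lower flavan has rings A (resorcinol), C (pyran) and B (central catechol, C1′–C6′). The upper flavan has rings D (resorcinol), F (pyran) and E (catechol). The target is fisetinidol-(4α→6′)-ent-epifisetinidol: upper 2R,3S,4R (2,3-trans-3,4-trans), lower 2S,3S (2,3-cis).
2. Cuts, in retrosynthetic order: seven O–benzyl bonds; C3–O and C4–H of ring F (syn hydroboration of a 4-arylflav-3-ene); C4–C4a of ring F (6-endo-dig hydroarylation of an aryl propargyl ether); C4(F)–C6′(B) (Sonogashira). Further back: both C2–O1 ether bonds (propargylic etherification) and, in ring C, C3–H (ketone reduction) and C4–C4a/C3=O (oxidative gold cyclisation).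
3. Enabling feature: in ring F the atoms C2–C3–C4 hang as a three-carbon chain on the phenol oxygen O1 of ring D. C4a is ortho to O1 and para to O7, C4 is bound to C6′ of ring B para to O3′, and O3 is trans to both aryl neighbours. Raising C3–C4 to an alkyne gives a slim linker without stereocentres that ring D can attack at C4. C2 alone then dictates C3 and C4.
4. Forward order: both halves come from the same pieces (3,4-bis(benzyloxy)benzaldehyde, an ethynyl unit, 3-(benzyloxy)phenol). Ring C is closed first, the halves are joined at the alkyne, ring F is closed last, then all benzyl groups are removed.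
5. Stereochemistry: C2 of each unit comes from enantioconvergent copper–pybox etherification with antipodal ligands. Lower C3 comes from bulky-hydride attack anti to ring B. Upper C3 and C4 come from syn hydroboration anti to ring E.

Key step: step 10

Assumption: the (S,S)-Ph-pybox copper catalyst is taken to give the (R)-ether 6 and its antipode the (S)-ether 12; if the sense of induction proves opposite, the two ligand antipodes are exchanged between steps 3 and 8 and nothing else changes.

**Step 1**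
Reactants: 1 3,4-bis(benzyloxy)benzaldehyde
Product: 2 4,5-bis(benzyloxy)-2-iodobenzaldehyde
Conditions: I2, AgOCOCF3, CH2Cl2, 0 °C to rt, dark
Reagents that add atoms: iodine, II
Why: Electrophilic aromatic iodination by trifluoroacetyl hypoiodite formed in situ should go to C6 of 1, which is para to the 3-benzyloxy group and the least crowded activated position, as in the halogenation of veratraldehyde-type aldehydes.

**Step 2**
Reactants: 2 4,5-bis(benzyloxy)-2-iodobenzaldehyde
Product: 4 rac-1-[4,5-bis(benzyloxy)-2-iodophenyl]prop-2-yn-1-yl acetate, via bromomagnesium alkoxide 3 (not isolated)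
Conditions: HC≡CMgBr, THF, −20 to 0 °C; then Ac2O, 0 °C to rt
Reagents that add atoms: ethynylmagnesium bromide, C#C[Mg]Br; acetic anhydride, CC(=O)OC(C)=O
Why: 1,2-addition of an alkynyl Grignard reagent, which is too weak to exchange with the aryl iodide, followed by O-acylation of the alkoxide in the same flask; the centre is left racemic because step 3 is enantioconvergent.

**Step 3**
Reactants: 4 rac-1-[4,5-bis(benzyloxy)-2-iodophenyl]prop-2-yn-1-yl acetate; 5 3-(benzyloxy)phenol
Product: 6 (R)-1,2-bis(benzyloxy)-4-{1-[3-(benzyloxy)phenoxy]prop-2-yn-1-yl}-5-iodobenzene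
Conditions: Cu(MeCN)4PF6 (5 mol %), (S,S)-Ph-pybox (6 mol %), iPr2NEt (1.2 equiv), PhCF3, −10 °C
Reagents that add atoms: none
Why: Copper-catalysed asymmetric propargylic etherification with a phenol: both enantiomers of 4 lose acetate to one planar copper allenylidene, and the pybox ligand decides the face on which the oxygen of 5 attacks the propargylic carbon, which sets C2 of the lower unit.

**Step 4**
Reactants: 6 (R)-1,2-bis(benzyloxy)-4-{1-[3-(benzyloxy)phenoxy]prop-2-yn-1-yl}-5-iodobenzene
Product: 7 (2S)-7-(benzyloxy)-2-[4,5-bis(benzyloxy)-2-iodophenyl]chroman-3-one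
Conditions: Me4tBuXPhosAuNTf2 (5 mol %), 2,6-dichloropyridine N-oxide (1.3 equiv), 4 Å MS, ClCH2CH2Cl, rt
Reagents that add atoms: 2,6-dichloropyridine N-oxide, [O-][n+]1c(Cl)cccc1Cl
Why: Gold-catalysed alkyne oxidation and cyclisation of a propargyl aryl ether to a chroman-3-one: the N-oxide adds to the internal carbon of the gold-bound terminal alkyne, and the α-oxo gold carbene at the terminal carbon is captured by the ring A carbon ortho to O1 and para to O7, so ring C closes with C3 already oxygenated and C2 untouched under neutral conditions.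

**Step 5**
Reactants: 7 (2S)-7-(benzyloxy)-2-[4,5-bis(benzyloxy)-2-iodophenyl]chroman-3-one
Product: 8 (2S,3S)-7-(benzyloxy)-2-[4,5-bis(benzyloxy)-2-iodophenyl]chroman-3-ol (2,3-cis)
Conditions: LiBH(s-Bu)3, LiBr, THF, −78 °C; H2O quench
Reagents that add atoms: none
Why: Diastereoselective ketone reduction with a bulky hydride, the reaction type used to turn 2,3-trans into 2,3-cis flavan-3-ols through the 3-ketone: hydride should arrive on the face opposite ring B and place the 3-OH cis to it (3S), and the low temperature protects the enolisable C2.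

**Step 6**
Reactants: 8 (2S,3S)-7-(benzyloxy)-2-[4,5-bis(benzyloxy)-2-iodophenyl]chroman-3-ol
Product: 9 (2S,3S)-3,7-bis(benzyloxy)-2-[4,5-bis(benzyloxy)-2-iodophenyl]chroman
Conditions: NaH, BnBr, Bu4NI (cat.), DMF, 0 °C to rt
Reagents that add atoms: benzyl bromide, BrCc1ccccc1
Why: Williamson etherification masks the 3-OH, which would otherwise add to the neighbouring gold-activated alkyne in step 10 and consume borane in step 11; with all phenols blocked no quinone methide can form, so C2 should not epimerise.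

**Step 7**
Reactants: 1 3,4-bis(benzyloxy)benzaldehyde
Product: 11 rac-1-[3,4-bis(benzyloxy)phenyl]prop-2-yn-1-yl acetate, via bromomagnesium alkoxide 10 (not isolated)
Conditions: HC≡CMgBr, THF, −20 to 0 °C; then Ac2O, 0 °C to rt
Reagents that add atoms: ethynylmagnesium bromide, C#C[Mg]Br; acetic anhydride, CC(=O)OC(C)=O
Why: Alkynyl Grignard addition and in situ O-acylation as in step 2, again giving a racemate that the next step converges.

**Step 8**
Reactants: 11 rac-1-[3,4-bis(benzyloxy)phenyl]prop-2-yn-1-yl acetate; 5 3-(benzyloxy)phenol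
Product: 12 (S)-1,2-bis(benzyloxy)-4-{1-[3-(benzyloxy)phenoxy]prop-2-yn-1-yl}benzene
Conditions: Cu(MeCN)4PF6 (5 mol %), (R,R)-Ph-pybox (6 mol %), iPr2NEt (1.2 equiv), PhCF3, −10 °C
Reagents that add atoms: none
Why: The same copper-catalysed asymmetric propargylic etherification with the antipodal ligand sets C2 of the upper unit in the opposite spatial sense, as the target requires.

**Step 9**
Reactants: 9 (2S,3S)-3,7-bis(benzyloxy)-2-[4,5-bis(benzyloxy)-2-iodophenyl]chroman; 12 (S)-1,2-bis(benzyloxy)-4-{1-[3-(benzyloxy)phenoxy]prop-2-yn-1-yl}benzene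
Product: 13 (2S,3S)-3,7-bis(benzyloxy)-2-{4,5-bis(benzyloxy)-2-[(3R)-3-[3-(benzyloxy)phenoxy]-3-[3,4-bis(benzyloxy)phenyl]prop-1-yn-1-yl]phenyl}chroman
Conditions: Pd(PPh3)2Cl2 (5 mol %), CuI (10 mol %), Et3N/THF, degassed, rt to 40 °C
Reagents that add atoms: none
Why: Sonogashira coupling forms the hindered C4(F)–C6′(B) bond through a rod-shaped alkyne that tolerates the bulky ortho substituent of the aryl iodide; the mild amine base leaves the propargylic centre alone, and its descriptor changes to R only by priority.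

**Step 10**
Reactants: 13 (2S,3S)-3,7-bis(benzyloxy)-2-{4,5-bis(benzyloxy)-2-[(3R)-3-[3-(benzyloxy)phenoxy]-3-[3,4-bis(benzyloxy)phenyl]prop-1-yn-1-yl]phenyl}chroman
Product: 14 (2S,3S)-3,7-bis(benzyloxy)-2-{4,5-bis(benzyloxy)-2-[(2S)-7-(benzyloxy)-2-[3,4-bis(benzyloxy)phenyl]-2H-chromen-4-yl]phenyl}chroman
Conditions: (JohnPhos)Au(MeCN)SbF6 (5 mol %), 2,6-di-tert-butyl-4-methylpyridine (10 mol %), 4 Å MS, CH2Cl2, 0 °C to rt, dark
Reagents that add atoms: none
Why: The cationic monovalent gold centre binds the alkyne, the ring D carbon that is ortho to O1 and para to the 7-benzyloxy group attacks C4 anti to gold, and rearomatisation followed by protodeauration at C3 should give the 4-arylflav-3-ene. The closest known reaction type is the gold-catalysed intramolecular hydroarylation of 3-arylprop-2-ynyl aryl ethers to 4-aryl-2H-chromenes. Ring F closes in the 6-endo-dig mode. No new stereocentre is formed: C2 is a spectator that must keep its configuration (descriptor S here only by priority), and the new C3=C4 bond is the relay through which C2 sets C3 and C4 in step 11. Endo over 5-exo closure is secured by ring B, whose 3′-benzyloxy group is para to the alkyne and places the developing positive charge on C4, and site selectivity on ring D is secured because the other ortho carbon lies between two oxygen substituents. Ionisation of the activated C2–O1 bond and participation of oxygen nucleophiles are held back by the buffered, acid-free catalyst, the low temperature and the benzyl cap on the lower 3-oxygen, while darkness avoids electrocyclic opening of the chromene.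

**Step 11**
Reactants: 14 (2S,3S)-3,7-bis(benzyloxy)-2-{4,5-bis(benzyloxy)-2-[(2S)-7-(benzyloxy)-2-[3,4-bis(benzyloxy)phenyl]-2H-chromen-4-yl]phenyl}chroman
Product: 16 (2R,3S,4R)-7-(benzyloxy)-2-[3,4-bis(benzyloxy)phenyl]-4-{4,5-bis(benzyloxy)-2-[(2S,3S)-3,7-bis(benzyloxy)chroman-2-yl]phenyl}chroman-3-ol, via C3-borane 15 (not isolated)
Conditions: BH3·THF, THF, 0 °C to rt; then NaOH, H2O2, H2O, 0 °C
Reagents that add atoms: borane, B; hydrogen peroxide, OO
Why: Hydroboration–oxidation, known for flav-3-enes: boron goes to the less substituted C3 and hydrogen to the diaryl-substituted C4 in a syn addition on the face of ring F opposite ring E (ring B can turn its ortho substituent to the ring E side), so oxidation with retention should give 3-OH trans to ring E (3S) and H-4 cis to 3-OH, that is ring B trans to 3-OH (4R).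

**Step 12**
Reactants: 16 (2R,3S,4R)-7-(benzyloxy)-2-[3,4-bis(benzyloxy)phenyl]-4-{4,5-bis(benzyloxy)-2-[(2S,3S)-3,7-bis(benzyloxy)chroman-2-yl]phenyl}chroman-3-ol
Product: 17 (2R,3S,4R)-2-(3,4-dihydroxyphenyl)-4-{2-[(2S,3S)-3,7-dihydroxychroman-2-yl]-4,5-dihydroxyphenyl}chroman-3,7-diol
Conditions: H2 (1 atm), Pd(OH)2/C, THF/MeOH, rt, work-up under argon
Reagents that add atoms: none
Why: Global hydrogenolysis of the seven benzyl ethers, the standard last step for oligomeric flavan-3-ols; the ring C2–O1 bonds and the C4–aryl bond are far slower to cleave than acyclic O-benzyl groups, and the neutral medium should not epimerise any centre.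

**Compound list**
1 | 3,4-bis(benzyloxy)benzaldehyde | O=Cc1ccc(OCc2ccccc2)c(OCc2ccccc2)c1 | starting material
2 | 4,5-bis(benzyloxy)-2-iodobenzaldehyde | O=Cc1cc(OCc2ccccc2)c(OCc2ccccc2)cc1I | intermediate
3 | bromomagnesium 1-[4,5-bis(benzyloxy)-2-iodophenyl]prop-2-yn-1-olate (racemic) | C#CC(O[Mg]Br)c1cc(OCc2ccccc2)c(OCc2ccccc2)cc1I | intermediate
4 | rac-1-[4,5-bis(benzyloxy)-2-iodophenyl]prop-2-yn-1-yl acetate | C#CC(OC(C)=O)c1cc(OCc2ccccc2)c(OCc2ccccc2)cc1I | intermediate
5 | 3-(benzyloxy)phenol | Oc1cccc(OCc2ccccc2)c1 | starting material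
6 | (R)-1,2-bis(benzyloxy)-4-{1-[3-(benzyloxy)phenoxy]prop-2-yn-1-yl}-5-iodobenzene | C#C[C@@H](Oc1cccc(OCc2ccccc2)c1)c1cc(OCc2ccccc2)c(OCc2ccccc2)cc1I | intermediate
7 | (2S)-7-(benzyloxy)-2-[4,5-bis(benzyloxy)-2-iodophenyl]chroman-3-one | c9ccccc9COc1ccc2c(c1)O[C@@H](c1cc(OCc9ccccc9)c(OCc9ccccc9)cc1I)C(=O)C2 | intermediate
8 | (2S,3S)-7-(benzyloxy)-2-[4,5-bis(benzyloxy)-2-iodophenyl]chroman-3-ol | c9ccccc9COc1ccc2c(c1)O[C@@H](c1cc(OCc9ccccc9)c(OCc9ccccc9)cc1I)[C@@H](O)C2 | intermediate
9 | (2S,3S)-3,7-bis(benzyloxy)-2-[4,5-bis(benzyloxy)-2-iodophenyl]chroman | c9ccccc9COc1ccc2c(c1)O[C@@H](c1cc(OCc9ccccc9)c(OCc9ccccc9)cc1I)[C@@H](OCc9ccccc9)C2 | intermediate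
10 | bromomagnesium 1-[3,4-bis(benzyloxy)phenyl]prop-2-yn-1-olate (racemic) | C#CC(O[Mg]Br)c1ccc(OCc2ccccc2)c(OCc2ccccc2)c1 | intermediate
11 | rac-1-[3,4-bis(benzyloxy)phenyl]prop-2-yn-1-yl acetate | C#CC(OC(C)=O)c1ccc(OCc2ccccc2)c(OCc2ccccc2)c1 | intermediate
12 | (S)-1,2-bis(benzyloxy)-4-{1-[3-(benzyloxy)phenoxy]prop-2-yn-1-yl}benzene | C#C[C@H](Oc1cccc(OCc2ccccc2)c1)c1ccc(OCc2ccccc2)c(OCc2ccccc2)c1 | intermediate
13 | coupled aryl propargyl ether (lower 2S,3S; propargylic carbon R) | c9ccccc9COc1ccc2c(c1)O[C@@H](c1cc(OCc9ccccc9)c(OCc9ccccc9)cc1C#C[C@H](Oc3cccc(OCc9ccccc9)c3)c3ccc(OCc9ccccc9)c(OCc9ccccc9)c3)[C@@H](OCc9ccccc9)C2 | intermediate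
14 | 4-arylflav-3-ene (lower 2S,3S; ring F C2 S) | c9ccccc9COc1ccc2c(c1)O[C@@H](c1cc(OCc9ccccc9)c(OCc9ccccc9)cc1C4=C[C@@H](c3ccc(OCc9ccccc9)c(OCc9ccccc9)c3)Oc3cc(OCc9ccccc9)ccc34)[C@@H](OCc9ccccc9)C2 | intermediate
15 | C3-borane of ring F (BH2 trans to ring E and trans to ring B) | c9ccccc9COc1ccc2c(c1)O[C@@H](c1cc(OCc9ccccc9)c(OCc9ccccc9)cc1[C@@H]4c3ccc(OCc9ccccc9)cc3O[C@H](c3ccc(OCc9ccccc9)c(OCc9ccccc9)c3)[C@H]4B)[C@@H](OCc9ccccc9)C2 | intermediate
16 | hepta-O-benzyl ether of the target (upper 2R,3S,4R; lower 2S,3S) | c9ccccc9COc1ccc2c(c1)O[C@@H](c1cc(OCc9ccccc9)c(OCc9ccccc9)cc1[C@@H]4c3ccc(OCc9ccccc9)cc3O[C@H](c3ccc(OCc9ccccc9)c(OCc9ccccc9)c3)[C@H]4O)[C@@H](OCc9ccccc9)C2 | intermediate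
17 | (2R,3S,4R)-2-(3,4-dihydroxyphenyl)-4-{2-[(2S,3S)-3,7-dihydroxychroman-2-yl]-4,5-dihydroxyphenyl}chroman-3,7-diol | Oc1ccc2c(c1)O[C@@H](c1cc(O)c(O)cc1[C@@H]1c3ccc(O)cc3O[C@H](c3ccc(O)c(O)c3)[C@H]1O)[C@@H](O)C2 | target

**Total step count:** 12. **Longest linear sequence:** 10 (steps 1–6, then 9–12).

**Steps most likely to fail**

Step 10. Three things may go wrong. The doubly activated C2–O1 bond may ionise and lose configuration at C2. The nearby benzyl ether oxygen may be drawn into the activated alkyne. The closure may be slowed by the ortho-flavanyl group.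
- The fallback sets out from 13 and comes back at 16, so it also bypasses the hydroboration, where β-elimination of the ring oxygen could interfere. It replaces the alkyne by an epoxide as the electrophile.
- Ruthenium-catalysed trans-hydrosilylation ([Cp*Ru(MeCN)3]PF6, (EtO)3SiH, CH2Cl2) should give the C4-triethoxysilyl (Z)-alkene F1.
- Protodesilylation (CuI, Bu4NF, THF) should give the (E)-1,3-diarylallyl aryl ether F2.
- Shi epoxidation with the D-fructose-derived ketone (KHSO5 as Oxone, K2CO3 buffer, MeCN/dimethoxymethane/H2O, 0 °C) should give the (3S,4R)-trans-epoxide F3.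
- A stereospecific intramolecular Friedel–Crafts epoxide–arene closure follows (hexafluoroisopropanol, 0 °C, or catalytic FeBr3/AgOTf). Ring D attacks C4 in the 6-endo mode with inversion, which should deliver 16 with the 3-OH and the 3,4-trans relation in place.

Step 4. Direct hydroarylation of the terminal alkyne by the electron-rich ring A may outrun oxygen transfer. The carbene may also be captured by ring B, or be over-oxidised.
- The fallback sets out from 6 and comes back at 7. It accepts the hydroarylation instead of fighting it.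
- (JohnPhos)Au(MeCN)SbF6 in CH2Cl2 should give the (2R)-2-aryl-2H-chromene F4.
- BH3·THF should add anti to ring B to give the C3-borane F5.
- NaOH/H2O2 should give the (2S,3R)-2,3-trans-chroman-3-ol F6.
- Dess–Martin periodinane in CH2Cl2 should oxidise it to 7.

Step 3. The electron-rich phenol may react through a ring carbon instead of oxygen, and face selection may be poor with the ortho-iodoaryl group next to the reacting carbon.
- The fallback sets out from 2 and comes back at 6. The centre is set by reagent-controlled carbonyl addition and then inverted.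
- Zinc-mediated asymmetric alkynylation (Me2Zn, trimethylsilylacetylene, the ProPhenol ligand antipode that delivers the S alcohol, toluene) should give the (S)-trimethylsilyl propargylic alcohol F7.
- Mitsunobu etherification with 5 (PPh3, DIAD, toluene, 0 °C) should proceed with inversion to the (R)-trimethylsilyl propargyl aryl ether F8.
- K2CO3 in MeOH should remove the silyl group to give 6.

**Further compounds**
F1 | step 10 | C4-triethoxysilyl (Z)-alkene (silicon on the carbon bound to ring B; ring B and C2 trans) | c9ccccc9COc1ccc2c(c1)O[C@@H](c1cc(OCc9ccccc9)c(OCc9ccccc9)cc1/C([Si](OCC)(OCC)OCC)=C/[C@H](Oc3cccc(OCc9ccccc9)c3)c3ccc(OCc9ccccc9)c(OCc9ccccc9)c3)[C@@H](OCc9ccccc9)C2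
F2 | step 10 | (E)-1,3-diarylallyl aryl ether | c9ccccc9COc1ccc2c(c1)O[C@@H](c1cc(OCc9ccccc9)c(OCc9ccccc9)cc1/C=C/[C@H](Oc3cccc(OCc9ccccc9)c3)c3ccc(OCc9ccccc9)c(OCc9ccccc9)c3)[C@@H](OCc9ccccc9)C2
F3 | step 10 | (3S,4R)-trans-epoxide (ring F numbering, C2 R) | c9ccccc9COc1ccc2c(c1)O[C@@H](c1cc(OCc9ccccc9)c(OCc9ccccc9)cc1[C@H]4O[C@@H]4[C@H](Oc3cccc(OCc9ccccc9)c3)c3ccc(OCc9ccccc9)c(OCc9ccccc9)c3)[C@@H](OCc9ccccc9)C2
F4 | step 4 | (2R)-7-(benzyloxy)-2-[4,5-bis(benzyloxy)-2-iodophenyl]-2H-chromene | c9ccccc9COc1ccc2c(c1)O[C@@H](c1cc(OCc9ccccc9)c(OCc9ccccc9)cc1I)C=C2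
F5 | step 4 | C3-borane of ring C (BH2 trans to ring B) | c9ccccc9COc1ccc2c(c1)O[C@@H](c1cc(OCc9ccccc9)c(OCc9ccccc9)cc1I)[C@H](B)C2
F6 | step 4 | (2S,3R)-7-(benzyloxy)-2-[4,5-bis(benzyloxy)-2-iodophenyl]chroman-3-ol (2,3-trans) | c9ccccc9COc1ccc2c(c1)O[C@@H](c1cc(OCc9ccccc9)c(OCc9ccccc9)cc1I)[C@H](O)C2
F7 | step 3 | (S)-1-[4,5-bis(benzyloxy)-2-iodophenyl]-3-(trimethylsilyl)prop-2-yn-1-ol | C[Si](C)(C)C#C[C@H](O)c1cc(OCc2ccccc2)c(OCc2ccccc2)cc1I
F8 | step 3 | (R)-{3-[4,5-bis(benzyloxy)-2-iodophenyl]-3-[3-(benzyloxy)phenoxy]prop-1-yn-1-yl}trimethylsilane | C[Si](C)(C)C#C[C@@H](Oc1cccc(OCc2ccccc2)c1)c1cc(OCc2ccccc2)c(OCc2ccccc2)cc1I
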